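**Plan**

- Retrosynthesis: the 1,4-dioxane is cut at both C7–O bonds (each oxygen stays on C6), giving two identical 6α-hydroxy-7-ketones. In this monomer ring A is cut at C3–C4 and C5–C10, then the side arms at C5–C6, C7–C8 and C1–C2.
- Enabling feature: in ring A the bonds C3–C4 and C5–C10 lie across the ring from each other, C4 (gem-dimethyl) is β to the oxygen-bearing C6 of ring B, and C10 is benzylic on ring C. Ring A is therefore the cycloadduct of an aryl diene C10=C1–C2=C3 and a β,β-dimethyl enone C4=C5–C6=O whose tether C6–C7–C8–C9 is ring B.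
- Forward order: ring C is bought; the diene arm goes on C9 and the oxygenated enone arm on C8; rings A and B close together in one intramolecular Diels–Alder reaction; ring B is adjusted to the 6α-hydroxy-7-ketone; the dioxane closes last by head-to-tail reductive dimerisation.
- Stereochemistry: the C7 carbinol (asymmetric transfer hydrogenation) controls C10 in the chelated endo cycloaddition. C5 and C6 are then reset from the Δ5-7-ketone by α-face addition opposite the axial C4 and C10 methyl groups. C7 and C7' come from axial hydride delivery to oxocarbenium ions.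

Key step: step 9

Remark: each half is numbered as an abietane (C1–C20, primed in the second half), α/β have their usual meaning (C10 methyl β), and compound 1 and the named reagents are taken to be commercial.

**Step 1**
Reactants: 1 4-bromo-3-methoxybenzaldehyde
Product: 2 3-methoxy-4-(propan-2-yl)benzaldehyde
Conditions: i-PrZnBr, Pd(OAc)2 (1 mol %), CPhos (2 mol %), THF/toluene, rt
Reagents that add atoms: isopropylzinc bromide, CC(C)[Zn]Br
Why: Negishi cross-coupling of a secondary alkylzinc halide with an aryl bromide, in which the CPhos ligand makes reductive elimination faster than β-hydride isomerisation to the n-propyl isomer and the aldehyde is tolerated.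

**Step 2**
Reactants: 2 3-methoxy-4-(propan-2-yl)benzaldehyde
Product: 3 2-bromo-5-methoxy-4-(propan-2-yl)benzaldehyde
Conditions: Br2, AcOH, rt
Reagents that add atoms: bromine, BrBr
Why: Electrophilic aromatic bromination is directed para to the methoxy group (the only free ortho position lies between OMe and CHO), as with 3-methoxybenzaldehydes, which puts bromine on the future C8 next to the aldehyde carbon that becomes C10.

**Step 3**
Reactants: 3 2-bromo-5-methoxy-4-(propan-2-yl)benzaldehyde
Product: 5 1-bromo-2-ethynyl-4-methoxy-5-(propan-2-yl)benzene, via diazoalkene 4 (not isolated)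
Conditions: dimethyl (1-diazo-2-oxopropyl)phosphonate, K2CO3, MeOH, 0 °C to rt
Reagents that add atoms: dimethyl (1-diazo-2-oxopropyl)phosphonate, COP(=O)(OC)C(=[N+]=[N-])C(C)=O
Why: Seyferth–Gilbert homologation in its Ohira–Bestmann form: methanolysis frees the diazomethylphosphonate anion, which olefinates the aldehyde, and loss of N2 with 1,2-hydrogen shift gives the terminal alkyne under conditions that leave the aryl bromide alone.

**Step 4**
Reactants: 5 1-bromo-2-ethynyl-4-methoxy-5-(propan-2-yl)benzene
Product: 7 1-bromo-4-methoxy-2-[(2E)-penta-2,4-dien-2-yl]-5-(propan-2-yl)benzene, via alkenylalane 6 (not isolated)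
Conditions: Me3Al, Cp2ZrCl2 (0.25 equiv), ClCH2CH2Cl, rt; then CH2=CHBr, Pd(PPh3)4 (5 mol %), ZnCl2 (20 mol %), THF, rt
Reagents that add atoms: trimethylaluminium, C[Al](C)C; vinyl bromide, C=CBr
Why: Zirconium-catalysed Negishi carboalumination adds methyl and aluminium syn across the terminal alkyne with methyl on the aryl-bearing carbon, and the palladium-catalysed coupling of the alkenylalane with vinyl bromide goes with retention, so the diene should form as the single (E) isomer (aryl trans to vinyl, methyl inside) while the electron-rich, ortho-substituted aryl bromide is far slower than vinyl bromide in oxidative addition.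

**Step 5**
Reactants: 7 1-bromo-4-methoxy-2-[(2E)-penta-2,4-dien-2-yl]-5-(propan-2-yl)benzene
Product: 10 N-methoxy-2-{4-methoxy-2-[(2E)-penta-2,4-dien-2-yl]-5-(propan-2-yl)phenyl}-N-methyl-2-oxoacetamide, via aryllithium 8 (not isolated), via lithium hemiaminal 9 (not isolated)
Conditions: n-BuLi, THF, −78 °C; then (MeO)MeNCOCON(Me)OMe, −78 to −20 °C; then aq NH4Cl
Reagents that add atoms: N,N'-dimethoxy-N,N'-dimethyloxamide, CON(C)C(=O)C(=O)N(C)OC
Why: Bromine–lithium exchange at −78 °C is faster than carbolithiation of the diene, and acylation of the aryllithium by the bis-Weinreb amide of oxalic acid stops at the chelated hemiaminal, which releases the α-keto Weinreb amide only on work-up (Weinreb ketone synthesis).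

**Step 6**
Reactants: 10 N-methoxy-2-{4-methoxy-2-[(2E)-penta-2,4-dien-2-yl]-5-(propan-2-yl)phenyl}-N-methyl-2-oxoacetamide
Product: 11 (2S)-2-hydroxy-N-methoxy-2-{4-methoxy-2-[(2E)-penta-2,4-dien-2-yl]-5-(propan-2-yl)phenyl}-N-methylacetamide
Conditions: RuCl[(R,R)-TsDPEN](p-cymene) (1 mol %), HCO2H/Et3N (5:2), DMF, rt
Reagents that add atoms: none
Why: Noyori–Ikariya asymmetric transfer hydrogenation of the activated aryl ketone of an α-keto amide sets the C7 carbinol, the (R,R) catalyst being expected to give the (S) alcohol with the aryl group in the place it takes in aryl alkyl ketone reductions.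

**Step 7**
Reactants: 11 (2S)-2-hydroxy-N-methoxy-2-{4-methoxy-2-[(2E)-penta-2,4-dien-2-yl]-5-(propan-2-yl)phenyl}-N-methylacetamide
Product: 12 (2S)-2-(benzyloxy)-N-methoxy-2-{4-methoxy-2-[(2E)-penta-2,4-dien-2-yl]-5-(propan-2-yl)phenyl}-N-methylacetamide
Conditions: BnBr, Ag2O, 4 Å MS, CH2Cl2, rt, dark
Reagents that add atoms: benzyl bromide, BrCc1ccccc1
Why: Silver-oxide-mediated Williamson benzylation needs no strong base and should therefore not racemise the acidic benzylic α-stereocentre, as with mandelic acid derivatives; the benzyl ether is the later chelating group.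

**Step 8**
Reactants: 12 (2S)-2-(benzyloxy)-N-methoxy-2-{4-methoxy-2-[(2E)-penta-2,4-dien-2-yl]-5-(propan-2-yl)phenyl}-N-methylacetamide
Product: 14 (1S)-1-(benzyloxy)-1-{4-methoxy-2-[(2E)-penta-2,4-dien-2-yl]-5-(propan-2-yl)phenyl}-4-methylpent-3-en-2-one, via magnesium hemiaminal 13 (not isolated)
Conditions: Me2C=CHMgBr, THF, −20 to 0 °C; then aq NH4Cl
Reagents that add atoms: 2-methylprop-1-enylmagnesium bromide, CC(C)=C[Mg]Br
Why: Weinreb ketone synthesis with an alkenyl Grignard reagent: the chelated magnesium hemiaminal prevents both over-addition and enolisation of the C7 centre and gives the β,β-dimethyl enone on work-up.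

**Step 9**
Reactants: 14 (1S)-1-(benzyloxy)-1-{4-methoxy-2-[(2E)-penta-2,4-dien-2-yl]-5-(propan-2-yl)phenyl}-4-methylpent-3-en-2-one
Product: 15 (5R,7S,10S)-7-(benzyloxy)-12-methoxyabieta-1,8,11,13-tetraen-6-one (7α-OBn, 5β-H, A/B cis)
Conditions: Me2AlCl (2.2 equiv), CH2Cl2 (0.01 M), −78 to −30 °C
Reagents that add atoms: none
Why: Two-point binding of the aluminium Lewis acid to the C6 carbonyl and the C7 benzyloxy oxygen makes a rigid, strongly activated chelate of the s-cis enone, and the tethered (E)-diene adds to it in an asynchronous concerted [4+2] cycloaddition in which the unhindered diene terminus C3 bonds to the enone β-carbon C4 ahead of the C10–C5 bond while positive charge builds at the tertiary benzylic C10; the closest known reaction type is the Lewis-acid-promoted type 1 intramolecular Diels–Alder reaction of 1,7,9-decatrien-3-ones, combined with the chelation-controlled Diels–Alder reactions of α'-oxygenated enones. Ring A closes as the cyclohexene of the cycloaddition itself and ring B as the six-membered ring spanned by the tether C6–C7–C8–C9. C5 is set by the chelate, because the aryl group on C7 that carries the diene stands above the chelate plane and the diene can reach only that face of the enone (H5 cis to H7), and C10 is set by the (E) geometry of the diene (aryl outside, methyl inside) together with the endo position of the chelated carbonyl (C10 methyl cis to H5), so the (S) carbinol should give the 10S adduct. The step needs endo over exo and chelate over open-chain control: endo is the usual preference of a Lewis-acid-bound enone and is reinforced because the exo mode would press the inside methyl group of the diene onto C6, and chelation is secured by the ether oxygen of the benzyl group and the excess of Me2AlCl. Only C10 has to survive from this step, since C7 is lost in step 11 and C5 in step 12, and any exo or non-chelate adduct is a diastereomer that can be separated here.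

**Step 10**
Reactants: 15 (5R,7S,10S)-7-(benzyloxy)-12-methoxyabieta-1,8,11,13-tetraen-6-one
Product: 16 (5R,7S,10S)-7-hydroxy-12-methoxyabieta-8,11,13-trien-6-one (7α-OH, 5β-H)
Conditions: H2 (1 atm), Pd/C, EtOAc, rt
Reagents that add atoms: none
Why: Heterogeneous hydrogenation saturates the cis-disubstituted C1=C2 bond and hydrogenolyses the primary benzylic C–O bond of the benzyl ether, which should cleave much faster than the hindered secondary C7–O bond.

**Step 11**
Reactants: 16 (5R,7S,10S)-7-hydroxy-12-methoxyabieta-8,11,13-trien-6-one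
Product: 17 (5R,6R,10S)-6-hydroxy-12-methoxyabieta-8,11,13-trien-7-one (drawn as the 6α-OH, 5β-H isomer)
Conditions: DBU (0.3 equiv), degassed toluene, 60 °C
Reagents that add atoms: none
Why: Base-catalysed α-ketol (acyloin) isomerisation through the C6/C7 enediol moves the carbonyl group into conjugation with the p-methoxyaryl ring, the thermodynamic direction, and the configurations that result at C5 and C6 do not matter because both centres are removed in step 12.

**Step 12**
Reactants: 17 (5R,6R,10S)-6-hydroxy-12-methoxyabieta-8,11,13-trien-7-one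
Product: 19 (10S)-12-methoxyabieta-5,8,11,13-tetraen-7-one, via mesylate 18 (not isolated)
Conditions: MsCl, Et3N, CH2Cl2, 0 °C; then DBU, LiBr (cat.), DMF, 100 °C
Reagents that add atoms: none
Why: Mesylation of the α-hydroxyl and base-induced β-elimination of H5 (the α-leaving-group route to enones, as in the dehydrobromination of α-bromo ketones) should give the Δ5-7-ketone, which keeps C10 as its only stereocentre.

**Step 13**
Reactants: 19 (10S)-12-methoxyabieta-5,8,11,13-tetraen-7-one
Product: 21 (5S,6R,10S)-6-hydroxy-12-methoxyabieta-8,11,13-trien-7-one (6α-OH, 5α-H), via hydroperoxide 20 (not isolated)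
Conditions: Mn(dpm)3 (5 mol %), PhSiH3, O2 (1 atm), i-PrOH/CH2Cl2, 0 °C to rt; then P(OEt)3
Reagents that add atoms: dioxygen, O=O
Why: Mukaiyama-type reductive α-hydroxylation of an enone: Mn–H hydrogen-atom transfer to the β-carbon C5 gives the α-keto radical at C6, O2 traps it and the phosphite reduces the hydroperoxide, and both hydrogen and oxygen should enter from the α-face because the β-face of ring B is covered by the axial C10 and C4β methyl groups, which sets 5α-H (A/B trans) and the equatorial 6α-OH.

**Step 14**
Reactants: 21 (5S,6R,10S)-6-hydroxy-12-methoxyabieta-8,11,13-trien-7-one (two molecules)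
Product: 24 target CNP0327150.1 (C2-symmetric 1,4-dioxane in which O-6α of each 12-methoxyabieta-8,11,13-triene half is bonded to C7β of the other), via silyl ether 22 (not isolated), via keto ether 23 (not isolated)
Conditions: (Me3Si)2NH, TMSOTf (5 mol %), CH2Cl2, rt; then Et3SiH (4 equiv), TMSOTf (0.5 equiv), CH2Cl2, −78 to −20 °C
Reagents that add atoms: none
Why: Proposed new method: TMSOTf activates the C7 ketone of one molecule for attack by the C6 silyl ether oxygen of a second, the O-silyl mixed ketal ionises to an aryl- and oxygen-stabilised oxocarbenium ion that Et3SiH reduces, and the same sequence then runs intramolecularly between the remaining silyl ether and ketone to close the 1,4-dioxane; the closest known reaction types are the TMSOTf/Et3SiH reductive etherification of ketones with silyl ethers and the silane reduction of cyclic hemiketals to cyclic ethers, here joined in a head-to-tail cyclodimerisation of an α-silyloxy ketone; hydride should enter each oxocarbenium ion axially from the α-face, so that both new C7–O bonds are equatorial (7β) and trans to the 6α-oxygen, and the single enantiomer of 21 can only give the C2-symmetric dimer.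

**Compound list**

1 | 4-bromo-3-methoxybenzaldehyde | COc1cc(C=O)ccc1Br | starting material
2 | 3-methoxy-4-(propan-2-yl)benzaldehyde | COc1cc(C=O)ccc1C(C)C | intermediate
3 | 2-bromo-5-methoxy-4-(propan-2-yl)benzaldehyde | COc1cc(C=O)c(Br)cc1C(C)C | intermediate
4 | 1-bromo-2-(2-diazoethenyl)-4-methoxy-5-(propan-2-yl)benzene | COc1cc(C=C=[N+]=[N-])c(Br)cc1C(C)C | intermediate
5 | 1-bromo-2-ethynyl-4-methoxy-5-(propan-2-yl)benzene | COc1cc(C#C)c(Br)cc1C(C)C | intermediate
6 | [(1E)-2-(2-bromo-5-methoxy-4-(propan-2-yl)phenyl)prop-1-en-1-yl]dimethylalumane | COc1cc(/C(C)=C/[Al](C)C)c(Br)cc1C(C)C | intermediate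
7 | 1-bromo-4-methoxy-2-[(2E)-penta-2,4-dien-2-yl]-5-(propan-2-yl)benzene | COc1cc(/C(C)=C/C=C)c(Br)cc1C(C)C | intermediate
8 | {4-methoxy-2-[(2E)-penta-2,4-dien-2-yl]-5-(propan-2-yl)phenyl}lithium | COc1cc(/C(C)=C/C=C)c([Li])cc1C(C)C | intermediate
9 | lithium hemiaminal from 8 and the oxamide (both configurations at the new carbon) | COc1cc(/C(C)=C/C=C)c(cc1C(C)C)C(O[Li])(N(C)OC)C(=O)N(C)OC | intermediate
10 | N-methoxy-2-{4-methoxy-2-[(2E)-penta-2,4-dien-2-yl]-5-(propan-2-yl)phenyl}-N-methyl-2-oxoacetamide | COc1cc(/C(C)=C/C=C)c(cc1C(C)C)C(=O)C(=O)N(C)OC | intermediate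
11 | (2S)-2-hydroxy-N-methoxy-2-{4-methoxy-2-[(2E)-penta-2,4-dien-2-yl]-5-(propan-2-yl)phenyl}-N-methylacetamide | COc1cc(/C(C)=C/C=C)c(cc1C(C)C)[C@H](O)C(=O)N(C)OC | intermediate
12 | (2S)-2-(benzyloxy)-N-methoxy-2-{4-methoxy-2-[(2E)-penta-2,4-dien-2-yl]-5-(propan-2-yl)phenyl}-N-methylacetamide | COc1cc(/C(C)=C/C=C)c(cc1C(C)C)[C@H](OCc1ccccc1)C(=O)N(C)OC | intermediate
13 | bromomagnesium hemiaminal from 12 and the Grignard reagent (both configurations at the new carbon) | COc1cc(/C(C)=C/C=C)c(cc1C(C)C)[C@H](OCc1ccccc1)C(O[Mg]Br)(C=C(C)C)N(C)OC | intermediate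
14 | (1S)-1-(benzyloxy)-1-{4-methoxy-2-[(2E)-penta-2,4-dien-2-yl]-5-(propan-2-yl)phenyl}-4-methylpent-3-en-2-one | COc1cc(/C(C)=C/C=C)c(cc1C(C)C)[C@H](OCc1ccccc1)C(=O)C=C(C)C | intermediate
15 | (5R,7S,10S)-7-(benzyloxy)-12-methoxyabieta-1,8,11,13-tetraen-6-one | COc1cc2c(cc1C(C)C)[C@H](OCc1ccccc1)C(=O)[C@@H]1C(C)(C)CC=C[C@]21C | intermediate
16 | (5R,7S,10S)-7-hydroxy-12-methoxyabieta-8,11,13-trien-6-one | COc1cc2c(cc1C(C)C)[C@H](O)C(=O)[C@@H]1C(C)(C)CCC[C@]21C | intermediate
17 | (5R,6R,10S)-6-hydroxy-12-methoxyabieta-8,11,13-trien-7-one | COc1cc2c(cc1C(C)C)C(=O)[C@H](O)[C@@H]1C(C)(C)CCC[C@]21C | intermediate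
18 | (5R,6R,10S)-12-methoxy-7-oxoabieta-8,11,13-trien-6-yl methanesulfonate | COc1cc2c(cc1C(C)C)C(=O)[C@H](OS(C)(=O)=O)[C@@H]1C(C)(C)CCC[C@]21C | intermediate
19 | (10S)-12-methoxyabieta-5,8,11,13-tetraen-7-one | COc1cc2c(cc1C(C)C)C(=O)C=C1C(C)(C)CCC[C@]21C | intermediate
20 | (5S,6R,10S)-6-hydroperoxy-12-methoxyabieta-8,11,13-trien-7-one | COc1cc2c(cc1C(C)C)C(=O)[C@H](OO)[C@H]1C(C)(C)CCC[C@]21C | intermediate
21 | (5S,6R,10S)-6-hydroxy-12-methoxyabieta-8,11,13-trien-7-one | COc1cc2c(cc1C(C)C)C(=O)[C@H](O)[C@H]1C(C)(C)CCC[C@]21C | intermediate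
22 | (5S,6R,10S)-12-methoxy-6-(trimethylsilyloxy)abieta-8,11,13-trien-7-one | COc1cc2c(cc1C(C)C)C(=O)[C@H](O[Si](C)(C)C)[C@H]1C(C)(C)CCC[C@]21C | intermediate
23 | 12-methoxy-7β-[(12-methoxy-7-oxoabieta-8,11,13-trien-6α-yl)oxy]-6α-(trimethylsilyloxy)abieta-8,11,13-triene | COc1cc2c(cc1C(C)C)[C@@H](O[C@H]1C(=O)c3cc(C(C)C)c(OC)cc3[C@@]3(C)CCCC(C)(C)[C@H]13)[C@H](O[Si](C)(C)C)[C@H]1C(C)(C)CCC[C@]21C | intermediate
24 | CNP0327150.1, 6α-O,7'β:7β,6'α-O-linked dimer of 12-methoxyabieta-8,11,13-triene (each half 5S,6R,7R,10S) | COc1cc2c(cc1C(C)C)[C@H]1O[C@H]3[C@H](O[C@@H]1[C@H]1C(C)(C)CCC[C@]21C)c1cc(C(C)C)c(OC)cc1[C@@]1(C)CCCC(C)(C)[C@H]31 | target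

**Step count and risks**

Total step count: 14. Longest linear sequence: 14 (the route is fully linear from 1).

Steps most likely to fail:

1. Step 14 (proposed new method). What may go wrong: hydride transfer to the silyl-activated ketone before the hindered silyl ether has added, so that the C7 oxygen is lost, or open-chain oligomerisation instead of ring closure. Fallback with known reactions, setting out from 21 and returning at 24: one portion of 21 is reduced with NaBH4 (hydride from the α-face) to (5S,6R,7R,10S)-12-methoxyabieta-8,11,13-triene-6,7-diol F1. Mitsunobu cyclodehydration (PPh3, DIAD) activates the benzylic 7β-hydroxyl, and the 6α-oxygen displaces it with inversion to give 6α,7α-epoxy-12-methoxyabieta-8,11,13-triene F2. BF3·OEt2-catalysed opening of F2 at the benzylic C7 by the 6α-hydroxyl of a second portion of 21 (inversion, 7β ether) gives 12-methoxy-7β-[(12-methoxy-7-oxoabieta-8,11,13-trien-6α-yl)oxy]abieta-8,11,13-trien-6α-ol F3, which lies in equilibrium with its cyclic hemiketal. Et3SiH/BF3·OEt2 reduction of that hemiketal (axial hydride) closes the dioxane and gives 24.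

2. Step 9. What may go wrong: cationic oligomerisation of the aryl diene by the Lewis acid, collapse of a stepwise intermediate through the enolate oxygen, or weak endo or chelate control so that the opposite C10 series leaks in. Fallback, setting out from 10 and returning at 19; it trades substrate control for catalyst control, uses a more reactive dienophile and never makes the ring-fusion carbon a stereocentre. Compound 10 reacts with 2-methylprop-1-enylmagnesium bromide at the Weinreb carbonyl to give 1-{4-methoxy-2-[(2E)-penta-2,4-dien-2-yl]-5-(propan-2-yl)phenyl}-4-methylpent-3-ene-1,2-dione F4. Its 1,2-dicarbonyl unit binds the chiral bis(oxazoline) complex of divalent copper [Cu(t-Bu-box)](SbF6)2, and the catalysed intramolecular Diels–Alder reaction followed by enolisation of the 6,7-dione should give 6-hydroxy-12-methoxyabieta-1,5,8,11,13-pentaen-7-one F5 (ligand enantiomer chosen for the 10β-methyl series). Triflation (Tf2O, pyridine) gives 12-methoxy-7-oxoabieta-1,5,8,11,13-pentaen-6-yl trifluoromethanesulfonate F6. Palladium-catalysed formate reduction (Pd(OAc)2, PPh3, HCO2H, Bu3N) gives 12-methoxyabieta-1,5,8,11,13-pentaen-7-one F7. Hydrogenation of the unhindered C1=C2 bond with RhCl(PPh3)3 gives 19.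

3. Step 13. What may go wrong: failure of hydrogen-atom transfer to the very hindered C5, or poor facial control when the C6 radical is trapped by O2. Fallback, setting out from 19 and returning at 21: hydrogenation over Pd/C from the α-face gives (5S,10S)-12-methoxyabieta-8,11,13-trien-7-one (sugiol methyl ether) F8, and its potassium enolate (KHMDS, THF, −78 °C) is hydroxylated on the α-face with 2-(benzenesulfonyl)-3-phenyloxaziridine to give 21.

**Further compounds**

F1 | step 14 | (5S,6R,7R,10S)-12-methoxyabieta-8,11,13-triene-6,7-diol | COc1cc2c(cc1C(C)C)[C@@H](O)[C@H](O)[C@H]1C(C)(C)CCC[C@]21C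
F2 | step 14 | 6α,7α-epoxy-12-methoxyabieta-8,11,13-triene | COc1cc2c(cc1C(C)C)[C@@H]1O[C@@H]1[C@H]1C(C)(C)CCC[C@]21C
F3 | step 14 | 12-methoxy-7β-[(12-methoxy-7-oxoabieta-8,11,13-trien-6α-yl)oxy]abieta-8,11,13-trien-6α-ol | COc1cc2c(cc1C(C)C)[C@@H](O[C@H]1C(=O)c3cc(C(C)C)c(OC)cc3[C@@]3(C)CCCC(C)(C)[C@H]13)[C@H](O)[C@H]1C(C)(C)CCC[C@]21C
F4 | step 9 | 1-{4-methoxy-2-[(2E)-penta-2,4-dien-2-yl]-5-(propan-2-yl)phenyl}-4-methylpent-3-ene-1,2-dione | COc1cc(/C(C)=C/C=C)c(cc1C(C)C)C(=O)C(=O)C=C(C)C
F5 | step 9 | 6-hydroxy-12-methoxyabieta-1,5,8,11,13-pentaen-7-one (10β-methyl) | COc1cc2c(cc1C(C)C)C(=O)C(O)=C1C(C)(C)CC=C[C@]21C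
F6 | step 9 | 12-methoxy-7-oxoabieta-1,5,8,11,13-pentaen-6-yl trifluoromethanesulfonate (10β-methyl) | COc1cc2c(cc1C(C)C)C(=O)C(OS(=O)(=O)C(F)(F)F)=C1C(C)(C)CC=C[C@]21C
F7 | step 9 | 12-methoxyabieta-1,5,8,11,13-pentaen-7-one (10β-methyl) | COc1cc2c(cc1C(C)C)C(=O)C=C1C(C)(C)CC=C[C@]21C
F8 | step 13 | (5S,10S)-12-methoxyabieta-8,11,13-trien-7-one | COc1cc2c(cc1C(C)C)C(=O)C[C@H]1C(C)(C)CCC[C@]21C
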